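**Retrosynthetic overview**

1. The strategy rests on ring A: four contiguous oxygens (O1 on C8a, OH on C8, OH on C7, OMe on C6) followed by C5–H and C4a. This is the atom pattern of a squaric ester (four carbons, four oxygens) extended by one CH=CH unit.
2. Target ⇐ tri-isopropyl ether (three O–iPr cleavages) ⇐ ring C closure (C2 inserted between O1 and C3) on a 2-hydroxydeoxybenzoin ⇐ oxidation of the C4 carbinol.
3. Ring A ⇐ 4-alkenyl-4-methoxy-2,3-diisopropoxycyclobutenone by 4π ring opening and 6π ring closure, forming the C4a–C8a bond and leaving the C8a–OH free.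
4. Cyclobutenone ⇐ diisopropyl squarate + (E)-vinyllithium + methyl triflate; vinyl iodide ⇐ terminal alkyne ⇐ arylacetaldehyde + ethynyl Grignard ⇐ ring B benzaldehyde.
5. Ring order: ring B is bought, ring A is made in step 8, ring C is closed in step 11.

Key step: step 8

Remark: the target has no stereocentre; the carbinol centre made in step 4 is racemic and the quaternary centre made in step 7 is uncontrolled, and both are erased (steps 8 and 10). Isoflavone numbering is used throughout.

**Route**

Step 1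
Reactants: 1 3-hydroxy-4,5-dimethoxybenzaldehyde
Product: 2 3-isopropoxy-4,5-dimethoxybenzaldehyde
Conditions: 2-bromopropane, K2CO3, DMF, 70 °C
Reagents that add atoms: 2-bromopropane, CC(C)Br
Why: Williamson etherification of the phenoxide with a secondary bromide in a dipolar aprotic solvent should proceed cleanly, the aldehyde being inert to carbonate.

Step 2
Reactants: 2 3-isopropoxy-4,5-dimethoxybenzaldehyde
Product: 3 1-isopropoxy-2,3-dimethoxy-5-(2-methoxyethenyl)benzene (E/Z mixture)
Conditions: Ph3P(CH2OMe)Cl, KOtBu, THF, 0 °C → rt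
Reagents that add atoms: (methoxymethyl)triphenylphosphonium chloride, COC[P+](c1ccccc1)(c1ccccc1)c1ccccc1.[Cl-]
Why: Wittig olefination with the methoxymethylene ylide should give the enol ether, whose E/Z ratio is irrelevant because both isomers hydrolyse to the same aldehyde.

Step 3
Reactants: 3 1-isopropoxy-2,3-dimethoxy-5-(2-methoxyethenyl)benzene
Product: 4 (3-isopropoxy-4,5-dimethoxyphenyl)acetaldehyde
Conditions: 2 M aq HCl, THF, 50 °C; crude product used at once
Reagents that add atoms: water, O
Why: Acid-catalysed enol ether hydrolysis (protonation, hemiacetal, loss of methanol) should unmask the homologated aldehyde without touching the aryl ethers, and immediate use avoids self-condensation of the arylacetaldehyde.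

Step 4
Reactants: 4 (3-isopropoxy-4,5-dimethoxyphenyl)acetaldehyde; 5 ethynylmagnesium bromide
Product: 6 rac-1-(3-isopropoxy-4,5-dimethoxyphenyl)but-3-yn-2-ol
Conditions: THF, −78 → 0 °C, aldehyde added to the Grignard reagent; then aq NH4Cl
Reagents that add atoms: none
Why: Grignard 1,2-addition of the weakly basic acetylide should outrun enolisation of the aldehyde and gives the future C4 carbinol as a racemate, which is acceptable because this centre is oxidised later.

Step 5
Reactants: 6 rac-1-(3-isopropoxy-4,5-dimethoxyphenyl)but-3-yn-2-ol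
Product: 7 rac-tert-butyl{[1-(3-isopropoxy-4,5-dimethoxyphenyl)but-3-yn-2-yl]oxy}dimethylsilane
Conditions: TBSCl, imidazole, DMF, rt
Reagents that add atoms: tert-butyldimethylsilyl chloride, CC(C)(C)[Si](C)(C)Cl
Why: Imidazole-promoted silylation of a secondary propargylic alcohol is reliable and gives an ether stable to the organometallic steps that follow.

Step 6
Reactants: 7 rac-tert-butyl{[1-(3-isopropoxy-4,5-dimethoxyphenyl)but-3-yn-2-yl]oxy}dimethylsilane
Product: 9 rac-tert-butyl{[(3E)-4-iodo-1-(3-isopropoxy-4,5-dimethoxyphenyl)but-3-en-2-yl]oxy}dimethylsilane, via alkenylzirconocene chloride 8 (not isolated)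
Conditions: Cp2Zr(H)Cl (Schwartz reagent), THF, rt; then I2, 0 °C
Reagents that add atoms: iodine, II
Why: Hydrozirconation adds Zr–H syn across the terminal alkyne with zirconium on the unhindered terminal carbon, and iodine cleaves the C–Zr bond with retention, so a single (E)-1-iodoalkene should result.

Step 7
Reactants: 9 rac-tert-butyl{[(3E)-4-iodo-1-(3-isopropoxy-4,5-dimethoxyphenyl)but-3-en-2-yl]oxy}dimethylsilane; 10 diisopropyl squarate
Product: 13 4-[(1E)-3-(tert-butyldimethylsilyloxy)-4-(3-isopropoxy-4,5-dimethoxyphenyl)but-1-en-1-yl]-2,3-diisopropoxy-4-methoxycyclobut-2-en-1-one (diastereomer mixture), via vinyllithium 11 (not isolated), via lithium alkoxide 12 (not isolated)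
Conditions: t-BuLi (2 equiv), Et2O, −78 °C; cannulated into 10, THF, −78 °C; then MeOTf, −78 → 0 °C
Reagents that add atoms: methyl trifluoromethanesulfonate, COS(=O)(=O)C(F)(F)F
Why: Iodine–lithium exchange with retention of alkene geometry, 1,2-addition of the vinyllithium to one squarate carbonyl (the remaining carbonyl becomes a deactivated vinylogous ester, and inverse addition limits double addition) and O-methylation of the tertiary alkoxide by the triflate should give the ether in one flask, the new quaternary centre being formed without control and destroyed in step 8.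

Step 8
Reactants: 13 4-[(1E)-3-(tert-butyldimethylsilyloxy)-4-(3-isopropoxy-4,5-dimethoxyphenyl)but-1-en-1-yl]-2,3-diisopropoxy-4-methoxycyclobut-2-en-1-one
Product: 16 rac-2-[1-(tert-butyldimethylsilyloxy)-2-(3-isopropoxy-4,5-dimethoxyphenyl)ethyl]-5,6-diisopropoxy-4-methoxyphenol, via dienylketene 14 (not isolated), via cyclohexadienone 15 (not isolated)
Conditions: toluene (degassed), 110 °C, argon
Reagents that add atoms: none
Why: Thermal conrotatory 4π opening cleaves the bond between the carbonyl carbon and the quaternary carbon to give dienylketene 14, whose disrotatory 6π electrocyclisation joins the ketene carbon (future C8a) to the distal alkene carbon (future C4a) to give cyclohexa-2,4-dienone 15, and enolisation of the C4a–H then gives the aromatic phenol. This is the known thermal ring expansion of squarate-derived 4-alkenyl-4-alkoxycyclobutenones to highly oxygenated phenols (Moore-type rearrangement). Ring A is closed as a six-membered carbocycle by 6π electrocyclisation with one new C–C bond, and no stereocentre is created, since the quaternary centre is consumed and the carbinol centre stays racemic. The step needs torquoselectivity, namely inward rotation of the alkenyl group toward the ketene, and this is secured by the geminal methoxy donor, which rotates outward. The oxygen pattern is fixed by connectivity and not by arene substitution rules: the methylated oxygen becomes the 6-OMe, the two squarate isopropoxy groups become O7 and O8, and the ketene oxygen becomes the free C8a–OH. Toluene at reflux rather than a hotter solvent is chosen so that the new ortho-hydroxybenzyl silyl ether does not lose silanol.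

Step 9
Reactants: 16 rac-2-[1-(tert-butyldimethylsilyloxy)-2-(3-isopropoxy-4,5-dimethoxyphenyl)ethyl]-5,6-diisopropoxy-4-methoxyphenol
Product: 17 rac-2-[1-hydroxy-2-(3-isopropoxy-4,5-dimethoxyphenyl)ethyl]-5,6-diisopropoxy-4-methoxyphenol
Conditions: TBAF, AcOH, THF, 0 °C → rt
Reagents that add atoms: none
Why: Fluoride-induced desilylation buffered with acetic acid should free the benzylic alcohol without strongly basic or acidic conditions that could ionise this ortho-hydroxy, para-alkoxy benzylic position.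

Step 10
Reactants: 17 rac-2-[1-hydroxy-2-(3-isopropoxy-4,5-dimethoxyphenyl)ethyl]-5,6-diisopropoxy-4-methoxyphenol
Product: 18 1-(2-hydroxy-3,4-diisopropoxy-5-methoxyphenyl)-2-(3-isopropoxy-4,5-dimethoxyphenyl)ethanone
Conditions: activated MnO2 (excess), CH2Cl2, rt
Reagents that add atoms: none
Why: Manganese dioxide is a neutral heterogeneous oxidant selective for benzylic alcohols, so the carbinol should be oxidised to the hydrogen-bonded ortho-hydroxyaryl ketone, erasing the last stereocentre.

Step 11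
Reactants: 18 1-(2-hydroxy-3,4-diisopropoxy-5-methoxyphenyl)-2-(3-isopropoxy-4,5-dimethoxyphenyl)ethanone
Product: 20 7,8-diisopropoxy-3-(3-isopropoxy-4,5-dimethoxyphenyl)-6-methoxy-4H-chromen-4-one, via enaminone 19 (not isolated)
Conditions: Me2NCH(OMe)2, toluene, 100 °C
Reagents that add atoms: N,N-dimethylformamide dimethyl acetal, COC(OC)N(C)C
Why: Condensation of the doubly activated methylene with the formamide acetal gives the enaminone, and 6-endo-trig addition of the phenol followed by loss of dimethylamine closes ring C, the standard deoxybenzoin route to isoflavones.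

Step 12
Reactants: 20 7,8-diisopropoxy-3-(3-isopropoxy-4,5-dimethoxyphenyl)-6-methoxy-4H-chromen-4-one
Product: 21 7,8-dihydroxy-3-(3-hydroxy-4,5-dimethoxyphenyl)-6-methoxy-4H-chromen-4-one (target)
Conditions: BCl3, CH2Cl2, −78 → 0 °C; then H2O
Reagents that add atoms: none
Why: Lewis acid dealkylation with BCl3 cleaves secondary isopropyl aryl ethers through an ionising pathway far faster than methyl ethers, and since C5 bears hydrogen there is no methoxy group peri to the carbonyl that chelation could remove.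

**Compound list**

1 | 3-hydroxy-4,5-dimethoxybenzaldehyde | COc1cc(C=O)cc(O)c1OC | starting material
2 | 3-isopropoxy-4,5-dimethoxybenzaldehyde | COc1cc(C=O)cc(OC(C)C)c1OC | intermediate
3 | 1-isopropoxy-2,3-dimethoxy-5-(2-methoxyethenyl)benzene (E/Z mixture) | COC=Cc1cc(OC(C)C)c(OC)c(OC)c1 | intermediate
4 | (3-isopropoxy-4,5-dimethoxyphenyl)acetaldehyde | O=CCc1cc(OC(C)C)c(OC)c(OC)c1 | intermediate
5 | ethynylmagnesium bromide | C#C[Mg]Br | starting material
6 | rac-1-(3-isopropoxy-4,5-dimethoxyphenyl)but-3-yn-2-ol | C#CC(O)Cc1cc(OC(C)C)c(OC)c(OC)c1 | intermediate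
7 | rac-tert-butyl{[1-(3-isopropoxy-4,5-dimethoxyphenyl)but-3-yn-2-yl]oxy}dimethylsilane | C#CC(O[Si](C)(C)C(C)(C)C)Cc1cc(OC(C)C)c(OC)c(OC)c1 | intermediate
8 | chloro[(1E)-3-(tert-butyldimethylsilyloxy)-4-(3-isopropoxy-4,5-dimethoxyphenyl)but-1-en-1-yl]zirconocene | Cl[Zr](/C=C/C(O[Si](C)(C)C(C)(C)C)Cc1cc(OC(C)C)c(OC)c(OC)c1)(C2C=CC=C2)C3C=CC=C3 | intermediate
9 | rac-tert-butyl{[(3E)-4-iodo-1-(3-isopropoxy-4,5-dimethoxyphenyl)but-3-en-2-yl]oxy}dimethylsilane | I/C=C/C(O[Si](C)(C)C(C)(C)C)Cc1cc(OC(C)C)c(OC)c(OC)c1 | intermediate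
10 | diisopropyl squarate (3,4-diisopropoxycyclobut-3-ene-1,2-dione) | CC(C)OC1=C(OC(C)C)C(=O)C1=O | starting material
11 | (1E)-3-(tert-butyldimethylsilyloxy)-4-(3-isopropoxy-4,5-dimethoxyphenyl)but-1-en-1-yllithium | [Li]/C=C/C(O[Si](C)(C)C(C)(C)C)Cc1cc(OC(C)C)c(OC)c(OC)c1 | intermediate
12 | lithium 1-[(1E)-3-(tert-butyldimethylsilyloxy)-4-(3-isopropoxy-4,5-dimethoxyphenyl)but-1-en-1-yl]-2,3-diisopropoxy-4-oxocyclobut-2-en-1-olate | [Li]OC1(/C=C/C(O[Si](C)(C)C(C)(C)C)Cc2cc(OC(C)C)c(OC)c(OC)c2)C(=O)C(OC(C)C)=C1OC(C)C | intermediate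
13 | 4-[(1E)-3-(tert-butyldimethylsilyloxy)-4-(3-isopropoxy-4,5-dimethoxyphenyl)but-1-en-1-yl]-2,3-diisopropoxy-4-methoxycyclobut-2-en-1-one (diastereomer mixture) | COC1(/C=C/C(O[Si](C)(C)C(C)(C)C)Cc2cc(OC(C)C)c(OC)c(OC)c2)C(=O)C(OC(C)C)=C1OC(C)C | intermediate
14 | (3Z,5E)-7-(tert-butyldimethylsilyloxy)-2,3-diisopropoxy-8-(3-isopropoxy-4,5-dimethoxyphenyl)-4-methoxyocta-1,3,5-trien-1-one | O=C=C(OC(C)C)/C(OC(C)C)=C(/OC)\C=C\C(O[Si](C)(C)C(C)(C)C)Cc1cc(OC(C)C)c(OC)c(OC)c1 | intermediate
15 | 6-[1-(tert-butyldimethylsilyloxy)-2-(3-isopropoxy-4,5-dimethoxyphenyl)ethyl]-2,3-diisopropoxy-4-methoxycyclohexa-2,4-dien-1-one | COC1=CC(C(O[Si](C)(C)C(C)(C)C)Cc2cc(OC(C)C)c(OC)c(OC)c2)C(=O)C(OC(C)C)=C1OC(C)C | intermediate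
16 | rac-2-[1-(tert-butyldimethylsilyloxy)-2-(3-isopropoxy-4,5-dimethoxyphenyl)ethyl]-5,6-diisopropoxy-4-methoxyphenol | COc1cc(C(O[Si](C)(C)C(C)(C)C)Cc2cc(OC(C)C)c(OC)c(OC)c2)c(O)c(OC(C)C)c1OC(C)C | intermediate
17 | rac-2-[1-hydroxy-2-(3-isopropoxy-4,5-dimethoxyphenyl)ethyl]-5,6-diisopropoxy-4-methoxyphenol | COc1cc(C(O)Cc2cc(OC(C)C)c(OC)c(OC)c2)c(O)c(OC(C)C)c1OC(C)C | intermediate
18 | 1-(2-hydroxy-3,4-diisopropoxy-5-methoxyphenyl)-2-(3-isopropoxy-4,5-dimethoxyphenyl)ethanone | COc1cc(C(=O)Cc2cc(OC(C)C)c(OC)c(OC)c2)c(O)c(OC(C)C)c1OC(C)C | intermediate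
19 | 3-(dimethylamino)-1-(2-hydroxy-3,4-diisopropoxy-5-methoxyphenyl)-2-(3-isopropoxy-4,5-dimethoxyphenyl)prop-2-en-1-one | COc1cc(C(=O)C(=CN(C)C)c2cc(OC(C)C)c(OC)c(OC)c2)c(O)c(OC(C)C)c1OC(C)C | intermediate
20 | 7,8-diisopropoxy-3-(3-isopropoxy-4,5-dimethoxyphenyl)-6-methoxy-4H-chromen-4-one | COc1cc2c(=O)c(-c3cc(OC(C)C)c(OC)c(OC)c3)coc2c(OC(C)C)c1OC(C)C | intermediate
21 | 7,8-dihydroxy-3-(3-hydroxy-4,5-dimethoxyphenyl)-6-methoxy-4H-chromen-4-one | COc1cc2c(=O)c(-c3cc(O)c(OC)c(OC)c3)coc2c(O)c1O | target

**Step count**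

Total step count: 12. Longest linear sequence: 12 steps (1 → 21).

**Steps most likely to fail**

Step 8 (key step). At the temperature needed for ring opening, the newly formed ortho-hydroxybenzyl silyl ether may lose tert-butyldimethylsilanol through an ortho-quinone methide and drift to a stilbene, or the ketene may be diverted before it closes. The fallback removes the carbinol from the thermal step; it sets out from squarate 10 and aldehyde 4 and returns at diol 17. Vinyllithium is added to 10 in THF at −78 °C to give lithium 1-ethenyl-2,3-diisopropoxy-4-oxocyclobut-2-en-1-olate F1, which is capped in the same flask with methyl triflate to give 4-ethenyl-2,3-diisopropoxy-4-methoxycyclobut-2-en-1-one F2. Heating F2 in toluene should open it to (3Z)-2,3-diisopropoxy-4-methoxyhexa-1,3,5-trien-1-one F3, which closes to 2,3-diisopropoxy-4-methoxycyclohexa-2,4-dien-1-one F4 and enolises to 2,3-diisopropoxy-4-methoxyphenol F5, a phenol with no benzylic leaving group. EtMgBr converts F5 into bromomagnesium 2,3-diisopropoxy-4-methoxyphenoxide F6, which in toluene should add to aldehyde 4 at its only free ortho carbon through a magnesium-chelated transition state (ortho-specific hydroxyalkylation of magnesium phenoxides), giving 17 after aq NH4Cl.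

Step 10. The electron-rich para-methoxyphenol may be oxidised toward a quinone in competition with the alcohol, or the doubly activated benzylic alcohol may ionise on the oxidant surface and dehydrate. The fallback masks the phenol before the oxidation; it sets out from phenol 16 and returns at ketone 18. Benzylation (BnBr, K2CO3, DMF) should give 2-(benzyloxy)-1-[1-(tert-butyldimethylsilyloxy)-2-(3-isopropoxy-4,5-dimethoxyphenyl)ethyl]-3,4-diisopropoxy-5-methoxybenzene F7. Desilylation (TBAF, THF) should give 1-[2-(benzyloxy)-3,4-diisopropoxy-5-methoxyphenyl]-2-(3-isopropoxy-4,5-dimethoxyphenyl)ethanol F8. Dess–Martin oxidation (NaHCO3, CH2Cl2) should give 1-[2-(benzyloxy)-3,4-diisopropoxy-5-methoxyphenyl]-2-(3-isopropoxy-4,5-dimethoxyphenyl)ethanone F9, and hydrogenolysis (H2, Pd/C, EtOAc) should then release 18.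

Step 7. O-Methylation of the hindered tertiary lithium alkoxide may be incomplete, or the alkoxide may decompose by ring opening while the flask warms before it is capped. The fallback separates addition from methylation; it sets out from vinyl iodide 9 and returns at cyclobutenone 13. Vinyllithium 11 and alkoxide 12 are generated as in step 7, but 12 is protonated at −78 °C with aq NH4Cl and the tertiary alcohol 4-[(1E)-3-(tert-butyldimethylsilyloxy)-4-(3-isopropoxy-4,5-dimethoxyphenyl)but-1-en-1-yl]-4-hydroxy-2,3-diisopropoxycyclobut-2-en-1-one F10 is isolated. Methylation under near-neutral conditions (MeI, Ag2O, K2CO3, MeCN, rt) should then give 13.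

**Further compounds**

F1 | step 8 | lithium 1-ethenyl-2,3-diisopropoxy-4-oxocyclobut-2-en-1-olate | [Li]OC1(C=C)C(=O)C(OC(C)C)=C1OC(C)C
F2 | step 8 | 4-ethenyl-2,3-diisopropoxy-4-methoxycyclobut-2-en-1-one (racemic) | COC1(C=C)C(=O)C(OC(C)C)=C1OC(C)C
F3 | step 8 | (3Z)-2,3-diisopropoxy-4-methoxyhexa-1,3,5-trien-1-one | O=C=C(OC(C)C)/C(OC(C)C)=C(/OC)C=C
F4 | step 8 | 2,3-diisopropoxy-4-methoxycyclohexa-2,4-dien-1-one | COC1=CCC(=O)C(OC(C)C)=C1OC(C)C
F5 | step 8 | 2,3-diisopropoxy-4-methoxyphenol | COc1ccc(O)c(OC(C)C)c1OC(C)C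
F6 | step 8 | bromomagnesium 2,3-diisopropoxy-4-methoxyphenoxide | COc1ccc(O[Mg]Br)c(OC(C)C)c1OC(C)C
F7 | step 10 | 2-(benzyloxy)-1-[1-(tert-butyldimethylsilyloxy)-2-(3-isopropoxy-4,5-dimethoxyphenyl)ethyl]-3,4-diisopropoxy-5-methoxybenzene (racemic) | COc1cc(C(O[Si](C)(C)C(C)(C)C)Cc2cc(OC(C)C)c(OC)c(OC)c2)c(OCc3ccccc3)c(OC(C)C)c1OC(C)C
F8 | step 10 | 1-[2-(benzyloxy)-3,4-diisopropoxy-5-methoxyphenyl]-2-(3-isopropoxy-4,5-dimethoxyphenyl)ethanol (racemic) | COc1cc(C(O)Cc2cc(OC(C)C)c(OC)c(OC)c2)c(OCc3ccccc3)c(OC(C)C)c1OC(C)C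
F9 | step 10 | 1-[2-(benzyloxy)-3,4-diisopropoxy-5-methoxyphenyl]-2-(3-isopropoxy-4,5-dimethoxyphenyl)ethanone | COc1cc(C(=O)Cc2cc(OC(C)C)c(OC)c(OC)c2)c(OCc3ccccc3)c(OC(C)C)c1OC(C)C
F10 | step 7 | 4-[(1E)-3-(tert-butyldimethylsilyloxy)-4-(3-isopropoxy-4,5-dimethoxyphenyl)but-1-en-1-yl]-4-hydroxy-2,3-diisopropoxycyclobut-2-en-1-one (diastereomer mixture) | OC1(/C=C/C(O[Si](C)(C)C(C)(C)C)Cc2cc(OC(C)C)c(OC)c(OC)c2)C(=O)C(OC(C)C)=C1OC(C)C
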